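**Retrosynthetic overview**
- Feature: ring A of the isoflavone is a phloroglucinol whose three oxygens all differ (C5-OH chelated to C4=O, C7-OH, ring oxygen O1 on C8a). It carries the 3-hydroxy-3-methylbutyl chain on C6 and H on C8, and is fused to pyranone ring C through C4a=C8a.
- Key disconnection: ring A is opened at C8a–C8, C7–C8, C5–C6 and C4a–C5. This gives a 5-aryl-4-oxopyran-2-yl diazomethyl ketone (C4a, C8a, C5, C8) and a 1-siloxyalkyne bearing the chain (C6, C7), so C6 versus C8 is never chosen on a preformed phloroglucinol.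
- Diazoketone: the C3–C1' biaryl bond comes from Suzuki coupling of a comenate C5 triflate with a 7-(methoxymethoxy)chromen-6-yl boronate. The boronate is made from 7-hydroxy-2,2-dimethylchroman-4-one by C6 bromination, reduction, elimination and borylation. The siloxyalkyne comes from methyl pent-4-ynoate by Grignard addition, silylation and acetylide oxygenation.
- Ring order: pyranone ring C is bought; the pyran ring of the chromene comes with the chromanone and receives its alkene early; ring A is formed last; acid and then fluoride unmask the phenols and the carbinol.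

Key step: step 14

Remark: comenic acid is taken as a purchased material (it is also the one-step catalytic air-oxidation product of kojic acid). The target has no stereocentre, so "racemic" appears only on transient intermediates.

**Boronate fragment**

Step 1
Reactants: 1 7-hydroxy-2,2-dimethylchroman-4-one
Product: 2 7-(methoxymethoxy)-2,2-dimethylchroman-4-one
Conditions: MOMCl, i-Pr2NEt, CH2Cl2, 0 °C to rt
Reagents that add atoms: chloromethyl methyl ether, COCCl
Why: O-alkylation (methoxymethylation) of the acidic para-acyl phenol with a hindered amine base that leaves the ketone untouched.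

Step 2
Reactants: 2 7-(methoxymethoxy)-2,2-dimethylchroman-4-one
Product: 3 6-bromo-7-(methoxymethoxy)-2,2-dimethylchroman-4-one
Conditions: NBS, DMF, 0 °C to rt
Reagents that add atoms: N-bromosuccinimide, O=C1CCC(=O)N1Br
Why: Electrophilic aromatic bromination should go to C6, which is para to O1, ortho to the C7 oxygen and less hindered than C8 between two oxygens, while C5 is not activated and DMF keeps the medium non-acidic for the acetal.

Step 3
Reactants: 3 6-bromo-7-(methoxymethoxy)-2,2-dimethylchroman-4-one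
Product: 4 6-bromo-7-(methoxymethoxy)-2,2-dimethylchroman-4-ol (racemic)
Conditions: NaBH4, MeOH/THF, 0 °C
Reagents that add atoms: none
Why: Borohydride reduction of the aryl ketone; the new C4 carbinol centre forms as a racemate and is destroyed in the next step.

Step 4
Reactants: 4 6-bromo-7-(methoxymethoxy)-2,2-dimethylchroman-4-ol (racemic)
Product: 6 6-bromo-7-(methoxymethoxy)-2,2-dimethyl-2H-chromene, via C4 mesylate 5 (not isolated)
Conditions: MsCl, Et3N, CH2Cl2, 0 °C to reflux
Reagents that add atoms: none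
Why: Sulfonylation then E1-type elimination: the C4 mesylate ionises readily because the cation is stabilised by the para C7 oxygen and by O1, and the amine removes H3 to give the conjugated chromene without acid that would cleave the acetal.

Step 5
Reactants: 6 6-bromo-7-(methoxymethoxy)-2,2-dimethyl-2H-chromene
Product: 8 2-[7-(methoxymethoxy)-2,2-dimethyl-2H-chromen-6-yl]-4,4,5,5-tetramethyl-1,3,2-dioxaborolane, via aryllithium 7 (not isolated)
Conditions: n-BuLi, THF, −78 °C; i-PrOBpin, −78 °C to rt; aq. NH4Cl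
Reagents that add atoms: 2-isopropoxy-4,4,5,5-tetramethyl-1,3,2-dioxaborolane, CC(C)OB1OC(C)(C)C(C)(C)O1
Why: Bromine–lithium exchange gives an aryllithium held by chelation to the ortho methoxymethoxy group, and borylation with the isopropoxyboronate traps it before any side reaction.

**Pyranone fragment and diazoketone**

Step 6
Reactants: 9 comenic acid (5-hydroxy-4-oxo-4H-pyran-2-carboxylic acid)
Product: 10 methyl 5-hydroxy-4-oxo-4H-pyran-2-carboxylate
Conditions: MeOH, H2SO4 (cat.), reflux
Reagents that add atoms: methanol, CO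
Why: Fischer esterification; the 4-pyranone and its enolic C5 hydroxyl are stable to hot acidic methanol.

Step 7
Reactants: 10 methyl 5-hydroxy-4-oxo-4H-pyran-2-carboxylate
Product: 11 methyl 4-oxo-5-(trifluoromethylsulfonyloxy)-4H-pyran-2-carboxylate
Conditions: Tf2O, pyridine, CH2Cl2, −20 to 0 °C
Reagents that add atoms: trifluoromethanesulfonic anhydride, O=S(=O)(OS(=O)(=O)C(F)(F)F)C(F)(F)F
Why: O-sulfonylation of the acidic enol-type C5 hydroxyl gives the pyranonyl triflate needed for cross-coupling.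

Step 8
Reactants: 11 methyl 4-oxo-5-(trifluoromethylsulfonyloxy)-4H-pyran-2-carboxylate; 8 2-[7-(methoxymethoxy)-2,2-dimethyl-2H-chromen-6-yl]-4,4,5,5-tetramethyl-1,3,2-dioxaborolane
Product: 12 methyl 5-[7-(methoxymethoxy)-2,2-dimethyl-2H-chromen-6-yl]-4-oxo-4H-pyran-2-carboxylate
Conditions: PdCl2(dppf)·CH2Cl2 (5 mol %), K3PO4, 1,4-dioxane/H2O (20:1), 70 °C
Reagents that add atoms: none
Why: Suzuki–Miyaura coupling; zerovalent palladium inserts readily into the C5–OTf bond of the electron-poor pyranone, and a weak base with little water limits ester and triflate hydrolysis.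

Step 9
Reactants: 12 methyl 5-[7-(methoxymethoxy)-2,2-dimethyl-2H-chromen-6-yl]-4-oxo-4H-pyran-2-carboxylate
Product: 13 5-[7-(methoxymethoxy)-2,2-dimethyl-2H-chromen-6-yl]-4-oxo-4H-pyran-2-carboxylic acid
Conditions: Me3SnOH, ClCH2CH2Cl, 70 °C; cold 5% aq. HCl wash
Reagents that add atoms: trimethyltin hydroxide, C[Sn](C)(C)O
Why: Trimethyltin hydroxide ester cleavage is nearly neutral, chosen because free hydroxide would add to C6 of the pyranone and open the ring.

Step 10
Reactants: 13 5-[7-(methoxymethoxy)-2,2-dimethyl-2H-chromen-6-yl]-4-oxo-4H-pyran-2-carboxylic acid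
Product: 15 2-diazo-1-{5-[7-(methoxymethoxy)-2,2-dimethyl-2H-chromen-6-yl]-4-oxo-4H-pyran-2-yl}ethan-1-one, via mixed anhydride 14 (not isolated)
Conditions: i-BuOCOCl, N-methylmorpholine, THF, −15 °C; CH2N2, Et2O, 0 °C to rt
Reagents that add atoms: diazomethane, C=[N+]=[N-]
Why: Acylation of diazomethane by a mixed carbonic anhydride (Arndt–Eistert-type diazoketone synthesis); activation without HCl spares the acetal, and the carbonate leaving group removes the proton of the acyldiazonium ion.

**Siloxyalkyne fragment**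

Step 11
Reactants: 16 methyl pent-4-ynoate
Product: 18 2-methylhex-5-yn-2-ol, via hex-5-yn-2-one 17 (not isolated)
Conditions: MeMgBr (3.3 equiv), THF, 0 °C to rt; aq. NH4Cl
Reagents that add atoms: methylmagnesium bromide, C[Mg]Br
Why: Double Grignard addition to the ester through the methyl ketone; the extra equivalent is taken up by the acetylenic C–H, which is restored on quench.

Step 12
Reactants: 18 2-methylhex-5-yn-2-ol
Product: 19 triethyl[(2-methylhex-5-yn-2-yl)oxy]silane
Conditions: Et3SiOTf, 2,6-lutidine, CH2Cl2, −78 to 0 °C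
Reagents that add atoms: triethylsilyl trifluoromethanesulfonate, CC[Si](CC)(CC)OS(=O)(=O)C(F)(F)F
Why: Silylation of the hindered tertiary alcohol with a silyl triflate masks the O–H that would quench the acetylide and later trap the ketene.

Step 13
Reactants: 19 triethyl[(2-methylhex-5-yn-2-yl)oxy]silane
Product: 22 triisopropyl{[5-methyl-5-(triethylsilyloxy)hex-1-yn-1-yl]oxy}silane, via lithium acetylide 20 (not isolated), via lithium ynolate 21 (not isolated)
Conditions: LiN(SiMe3)2 (2.2 equiv), t-BuOOH (decane), THF, −78 to 0 °C; i-Pr3SiOTf, −78 to 0 °C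
Reagents that add atoms: tert-butyl hydroperoxide, CC(C)(C)OO; triisopropylsilyl trifluoromethanesulfonate, CC(C)[Si](C(C)C)(C(C)C)OS(=O)(=O)C(F)(F)F
Why: Julia-type siloxyalkyne synthesis: the acetylide attacks the peroxide oxygen of lithium tert-butyl peroxide with loss of tert-butoxide to give the ynolate, and the bulky silyl triflate silylates it on oxygen, not carbon.

**Ring A and end game**

Step 14
Reactants: 15 2-diazo-1-{5-[7-(methoxymethoxy)-2,2-dimethyl-2H-chromen-6-yl]-4-oxo-4H-pyran-2-yl}ethan-1-one; 22 triisopropyl{[5-methyl-5-(triethylsilyloxy)hex-1-yn-1-yl]oxy}silane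
Product: 27 5-hydroxy-3-[7-(methoxymethoxy)-2,2-dimethyl-2H-chromen-6-yl]-6-[3-methyl-3-(triethylsilyloxy)butyl]-7-(triisopropylsilyloxy)-4H-chromen-4-one, via pyranonylketene 23 (not isolated), via cyclobutenone 24 (not isolated), via dienylketene 25 (not isolated), via cyclohexadienone 26 (not isolated)
Conditions: 22 (1.3 equiv), hν (440 nm LEDs), ClCH2CH2Cl, 25 °C; then 80 °C
Reagents that add atoms: none
Why: Visible light should expel N2 from 15 and the pyranonyl group shift to the carbene carbon (Wolff rearrangement, forming C8a–C8) to give ketene 23, whose electrophilic central carbon is attacked by the alkyl-bearing, nucleophilic carbon of siloxyalkyne 22 in a [2+2] cycloaddition (C5–C6 and C7–C8) giving cyclobutenone 24. On warming, 24 should open by a four-electron conrotatory electrocyclic cleavage to dienylketene 25, which closes ring A by a thermally allowed six-electron disrotatory electrocyclisation (six-membered carbocycle, C5–C4a bond) onto the pyranone C3–H carbon, and enolisation of dienone 26 gives the C5 phenol. This is the diazoketone–siloxyalkyne form of the Danheiser benzannulation, established for alkenyl, aryl and heteroaryl diazomethyl ketones, here with the pyranone C2=C3 bond as the third π component. No stereocentre is formed in 27; those in 24 and 26 are transient and racemic. The regiochemistry needed, chain between the two oxygens, follows from the polarisation of the ynol ether, and the ring closure has no alternative because C3 is the only carbon joined by a double bond to the ketene-bearing pyranone carbon. Visible light is chosen so that only the diazo n–π* band is excited and the chromene and pyranone chromophores are not.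

Step 15
Reactants: 27 5-hydroxy-3-[7-(methoxymethoxy)-2,2-dimethyl-2H-chromen-6-yl]-6-[3-methyl-3-(triethylsilyloxy)butyl]-7-(triisopropylsilyloxy)-4H-chromen-4-one
Product: 28 5-hydroxy-3-(7-hydroxy-2,2-dimethyl-2H-chromen-6-yl)-6-(3-hydroxy-3-methylbutyl)-7-(triisopropylsilyloxy)-4H-chromen-4-one
Conditions: 2 M HCl, MeOH/THF, 40 °C
Reagents that add atoms: none
Why: Acid-catalysed acetal exchange removes the methoxymethyl group and solvolysis removes the triethylsilyl ether, while the aryl triisopropylsilyl ether should persist, so the C7 oxygen cannot close onto the side chain and the chelated C5 hydroxyl is a poor nucleophile.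

Step 16
Reactants: 28 5-hydroxy-3-(7-hydroxy-2,2-dimethyl-2H-chromen-6-yl)-6-(3-hydroxy-3-methylbutyl)-7-(triisopropylsilyloxy)-4H-chromen-4-one
Product: 29 5,7-dihydroxy-3-(7-hydroxy-2,2-dimethyl-2H-chromen-6-yl)-6-(3-hydroxy-3-methylbutyl)-4H-chromen-4-one
Conditions: Bu4NF, AcOH, THF, 0 °C
Reagents that add atoms: none
Why: Fluoride-induced cleavage of the aryl silyl ether; buffering with acetic acid keeps the medium from opening the pyranone ring.

**Compound list**
1 | 7-hydroxy-2,2-dimethylchroman-4-one | CC1(C)CC(=O)c2ccc(O)cc2O1 | starting material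
2 | 7-(methoxymethoxy)-2,2-dimethylchroman-4-one | CC1(C)CC(=O)c2ccc(OCOC)cc2O1 | intermediate
3 | 6-bromo-7-(methoxymethoxy)-2,2-dimethylchroman-4-one | CC1(C)CC(=O)c2cc(Br)c(OCOC)cc2O1 | intermediate
4 | 6-bromo-7-(methoxymethoxy)-2,2-dimethylchroman-4-ol (racemic) | CC1(C)CC(O)c2cc(Br)c(OCOC)cc2O1 | intermediate
5 | 6-bromo-7-(methoxymethoxy)-2,2-dimethylchroman-4-yl methanesulfonate (racemic, not isolated) | CC1(C)CC(OS(C)(=O)=O)c2cc(Br)c(OCOC)cc2O1 | intermediate
6 | 6-bromo-7-(methoxymethoxy)-2,2-dimethyl-2H-chromene | CC1(C)C=Cc2cc(Br)c(OCOC)cc2O1 | intermediate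
7 | [7-(methoxymethoxy)-2,2-dimethyl-2H-chromen-6-yl]lithium (not isolated) | CC1(C)C=Cc2cc([Li])c(OCOC)cc2O1 | intermediate
8 | 2-[7-(methoxymethoxy)-2,2-dimethyl-2H-chromen-6-yl]-4,4,5,5-tetramethyl-1,3,2-dioxaborolane | CC1(C)C=Cc2cc(B3OC(C)(C)C(C)(C)O3)c(OCOC)cc2O1 | intermediate
9 | comenic acid (5-hydroxy-4-oxo-4H-pyran-2-carboxylic acid) | OC(=O)c1cc(=O)c(O)co1 | starting material
10 | methyl 5-hydroxy-4-oxo-4H-pyran-2-carboxylate | COC(=O)c1cc(=O)c(O)co1 | intermediate
11 | methyl 4-oxo-5-(trifluoromethylsulfonyloxy)-4H-pyran-2-carboxylate | COC(=O)c1cc(=O)c(OS(=O)(=O)C(F)(F)F)co1 | intermediate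
12 | methyl 5-[7-(methoxymethoxy)-2,2-dimethyl-2H-chromen-6-yl]-4-oxo-4H-pyran-2-carboxylate | COC(=O)c1cc(=O)c(-c2cc3c(cc2OCOC)OC(C)(C)C=C3)co1 | intermediate
13 | 5-[7-(methoxymethoxy)-2,2-dimethyl-2H-chromen-6-yl]-4-oxo-4H-pyran-2-carboxylic acid | OC(=O)c1cc(=O)c(-c2cc3c(cc2OCOC)OC(C)(C)C=C3)co1 | intermediate
14 | isobutyl carbonic anhydride of acid 13 (not isolated) | CC(C)COC(=O)OC(=O)c1cc(=O)c(-c2cc3c(cc2OCOC)OC(C)(C)C=C3)co1 | intermediate
15 | 2-diazo-1-{5-[7-(methoxymethoxy)-2,2-dimethyl-2H-chromen-6-yl]-4-oxo-4H-pyran-2-yl}ethan-1-one | [N-]=[N+]=CC(=O)c1cc(=O)c(-c2cc3c(cc2OCOC)OC(C)(C)C=C3)co1 | intermediate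
16 | methyl pent-4-ynoate | C#CCCC(=O)OC | starting material
17 | hex-5-yn-2-one (not isolated) | CC(=O)CCC#C | intermediate
18 | 2-methylhex-5-yn-2-ol | CC(C)(O)CCC#C | intermediate
19 | triethyl[(2-methylhex-5-yn-2-yl)oxy]silane | CC(C)(CCC#C)O[Si](CC)(CC)CC | intermediate
20 | lithium 5-methyl-5-(triethylsilyloxy)hex-1-yn-1-ide (not isolated) | [Li]C#CCCC(C)(C)O[Si](CC)(CC)CC | intermediate
21 | lithium 5-methyl-5-(triethylsilyloxy)hex-1-yn-1-olate (not isolated) | [Li+].[O-]C#CCCC(C)(C)O[Si](CC)(CC)CC | intermediate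
22 | triisopropyl{[5-methyl-5-(triethylsilyloxy)hex-1-yn-1-yl]oxy}silane | CC(C)(CCC#CO[Si](C(C)C)(C(C)C)C(C)C)O[Si](CC)(CC)CC | intermediate
23 | 2-{5-[7-(methoxymethoxy)-2,2-dimethyl-2H-chromen-6-yl]-4-oxo-4H-pyran-2-yl}ethenone (not isolated) | O=C=Cc1cc(=O)c(-c2cc3c(cc2OCOC)OC(C)(C)C=C3)co1 | intermediate
24 | 4-{5-[7-(methoxymethoxy)-2,2-dimethyl-2H-chromen-6-yl]-4-oxo-4H-pyran-2-yl}-2-[3-methyl-3-(triethylsilyloxy)butyl]-3-(triisopropylsilyloxy)cyclobut-2-en-1-one (racemic, not isolated) | O=C1C(CCC(C)(C)O[Si](CC)(CC)CC)=C(O[Si](C(C)C)(C(C)C)C(C)C)C1c1cc(=O)c(-c2cc3c(cc2OCOC)OC(C)(C)C=C3)co1 | intermediate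
25 | 4-{5-[7-(methoxymethoxy)-2,2-dimethyl-2H-chromen-6-yl]-4-oxo-4H-pyran-2-yl}-2-[3-methyl-3-(triethylsilyloxy)butyl]-3-(triisopropylsilyloxy)buta-1,3-dien-1-one, pyranonyl cis to the ketene carbon (not isolated) | O=C=C(CCC(C)(C)O[Si](CC)(CC)CC)/C(O[Si](C(C)C)(C(C)C)C(C)C)=C\c1cc(=O)c(-c2cc3c(cc2OCOC)OC(C)(C)C=C3)co1 | intermediate
26 | 3-[7-(methoxymethoxy)-2,2-dimethyl-2H-chromen-6-yl]-6-[3-methyl-3-(triethylsilyloxy)butyl]-7-(triisopropylsilyloxy)-4aH-chromene-4,5-dione (racemic, not isolated) | O=C1C(CCC(C)(C)O[Si](CC)(CC)CC)=C(O[Si](C(C)C)(C(C)C)C(C)C)C=C2OC=C(-c3cc4c(cc3OCOC)OC(C)(C)C=C4)C(=O)C12 | intermediate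
27 | 5-hydroxy-3-[7-(methoxymethoxy)-2,2-dimethyl-2H-chromen-6-yl]-6-[3-methyl-3-(triethylsilyloxy)butyl]-7-(triisopropylsilyloxy)-4H-chromen-4-one | CC(C)(CCc1c(O[Si](C(C)C)(C(C)C)C(C)C)cc2occ(-c3cc4c(cc3OCOC)OC(C)(C)C=C4)c(=O)c2c1O)O[Si](CC)(CC)CC | intermediate
28 | 5-hydroxy-3-(7-hydroxy-2,2-dimethyl-2H-chromen-6-yl)-6-(3-hydroxy-3-methylbutyl)-7-(triisopropylsilyloxy)-4H-chromen-4-one | CC(C)(O)CCc1c(O[Si](C(C)C)(C(C)C)C(C)C)cc2occ(-c3cc4c(cc3O)OC(C)(C)C=C4)c(=O)c2c1O | intermediate
29 | 5,7-dihydroxy-3-(7-hydroxy-2,2-dimethyl-2H-chromen-6-yl)-6-(3-hydroxy-3-methylbutyl)-4H-chromen-4-one | CC(C)(O)CCc1c(O)cc2occ(-c3cc4c(cc3O)OC(C)(C)C=C4)c(=O)c2c1O | target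

**Step count and risk**
Total steps: 16. Longest linear sequence: 11 steps (steps 1–5, 8–10, 14–16).

Steps most likely to fail:

1. Step 14. The electron-poor pyranonyl group may migrate sluggishly in the Wolff shift. The 3-arylpyranone and chromene chromophores may absorb the light and degrade. The electron-rich chromene alkene may capture the ketene in competition with the siloxyalkyne. Fallback, setting out from 11 and 22 and returning at 27: the annulation is moved ahead of the biaryl coupling so that it runs on a simple substrate. Triflate 11 is hydrolysed under acid (6 M HCl, AcOH, 90 °C; nothing acid-labile is present) to 4-oxo-5-(trifluoromethylsulfonyloxy)-4H-pyran-2-carboxylic acid F1. As in step 10, this is taken through its isobutyl carbonic mixed anhydride F2 to the 5-triflyloxypyranonyl diazomethyl ketone F3. Irradiation of F3 with 22 and warming, as in step 14, should pass through the triflyloxypyranonylketene F4, the cyclobutenone F5, the dienylketene F6 and the cyclohexadienone F7. The product should be 5-hydroxy-6-[3-methyl-3-(triethylsilyloxy)butyl]-4-oxo-7-(triisopropylsilyloxy)-4H-chromen-3-yl trifluoromethanesulfonate F8. Suzuki coupling of F8 with boronate 8 (PdCl2(dppf)·CH2Cl2, K3PO4, 1,4-dioxane, 70 °C) then installs the chromenyl ring last and gives 27.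

2. Step 8. The basic aqueous medium may cleave the electron-poor triflate at sulfur, saponify the ester or open the pyranone, and the electron-rich ortho-alkoxy boronate may protodeboronate. Fallback, setting out from 6 and returning at 12: a base-free Stille coupling. Bromide 6 is lithiated as in step 5 (aryllithium 7) and quenched with Bu3SnCl to give tributyl[7-(methoxymethoxy)-2,2-dimethyl-2H-chromen-6-yl]stannane F9. This is coupled with triflate 11 (Pd(PPh3)4, CuI, LiCl, 1,4-dioxane, 80 °C) to give 12.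

3. Step 15. Under protic acid the freed tertiary carbinol may ionise and close onto the C5 phenol, and methanol may add across the chromene double bond. Fallback, setting out from 27 and returning at 29: the acetal is removed without protic acid while the carbinol stays silylated. Me3SiOTf with 2,2'-bipyridyl (CH2Cl2, 0 °C) transfers the methoxymethyl group to the bipyridine and should leave the aryl trimethylsilyl ether F10. Water then hydrolyses it to 5-hydroxy-3-(7-hydroxy-2,2-dimethyl-2H-chromen-6-yl)-6-[3-methyl-3-(triethylsilyloxy)butyl]-7-(triisopropylsilyloxy)-4H-chromen-4-one F11. Bu4NF/AcOH (THF, rt) then removes both remaining silyl groups from F11 in one operation to give 29.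

**Further compounds**
F1 | step 14 | 4-oxo-5-(trifluoromethylsulfonyloxy)-4H-pyran-2-carboxylic acid | OC(=O)c1cc(=O)c(OS(=O)(=O)C(F)(F)F)co1
F2 | step 14 | isobutyl carbonic anhydride of F1 | CC(C)COC(=O)OC(=O)c1cc(=O)c(OS(=O)(=O)C(F)(F)F)co1
F3 | step 14 | 6-(2-diazoacetyl)-4-oxo-4H-pyran-3-yl trifluoromethanesulfonate | [N-]=[N+]=CC(=O)c1cc(=O)c(OS(=O)(=O)C(F)(F)F)co1
F4 | step 14 | 4-oxo-6-(2-oxoethenyl)-4H-pyran-3-yl trifluoromethanesulfonate | O=C=Cc1cc(=O)c(OS(=O)(=O)C(F)(F)F)co1
F5 | step 14 | 6-{3-[3-methyl-3-(triethylsilyloxy)butyl]-4-oxo-2-(triisopropylsilyloxy)cyclobut-2-en-1-yl}-4-oxo-4H-pyran-3-yl trifluoromethanesulfonate (racemic) | O=C1C(CCC(C)(C)O[Si](CC)(CC)CC)=C(O[Si](C(C)C)(C(C)C)C(C)C)C1c1cc(=O)c(OS(=O)(=O)C(F)(F)F)co1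
F6 | step 14 | 6-{3-[3-methyl-3-(triethylsilyloxy)butyl]-4-oxo-2-(triisopropylsilyloxy)buta-1,3-dien-1-yl}-4-oxo-4H-pyran-3-yl trifluoromethanesulfonate, pyranonyl cis to the ketene carbon | O=C=C(CCC(C)(C)O[Si](CC)(CC)CC)/C(O[Si](C(C)C)(C(C)C)C(C)C)=C\c1cc(=O)c(OS(=O)(=O)C(F)(F)F)co1
F7 | step 14 | 6-[3-methyl-3-(triethylsilyloxy)butyl]-4,5-dioxo-7-(triisopropylsilyloxy)-4a,5-dihydro-4H-chromen-3-yl trifluoromethanesulfonate (racemic) | O=C1C(CCC(C)(C)O[Si](CC)(CC)CC)=C(O[Si](C(C)C)(C(C)C)C(C)C)C=C2OC=C(OS(=O)(=O)C(F)(F)F)C(=O)C12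
F8 | step 14 | 5-hydroxy-6-[3-methyl-3-(triethylsilyloxy)butyl]-4-oxo-7-(triisopropylsilyloxy)-4H-chromen-3-yl trifluoromethanesulfonate | CC(C)(CCc1c(O[Si](C(C)C)(C(C)C)C(C)C)cc2occ(OS(=O)(=O)C(F)(F)F)c(=O)c2c1O)O[Si](CC)(CC)CC
F9 | step 8 | tributyl[7-(methoxymethoxy)-2,2-dimethyl-2H-chromen-6-yl]stannane | CCCC[Sn](CCCC)(CCCC)c1cc2c(cc1OCOC)OC(C)(C)C=C2
F10 | step 15 | 5-hydroxy-3-[2,2-dimethyl-7-(trimethylsilyloxy)-2H-chromen-6-yl]-6-[3-methyl-3-(triethylsilyloxy)butyl]-7-(triisopropylsilyloxy)-4H-chromen-4-one | CC(C)(CCc1c(O[Si](C(C)C)(C(C)C)C(C)C)cc2occ(-c3cc4c(cc3O[Si](C)(C)C)OC(C)(C)C=C4)c(=O)c2c1O)O[Si](CC)(CC)CC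
F11 | step 15 | 5-hydroxy-3-(7-hydroxy-2,2-dimethyl-2H-chromen-6-yl)-6-[3-methyl-3-(triethylsilyloxy)butyl]-7-(triisopropylsilyloxy)-4H-chromen-4-one | CC(C)(CCc1c(O[Si](C(C)C)(C(C)C)C(C)C)cc2occ(-c3cc4c(cc3O)OC(C)(C)C=C4)c(=O)c2c1O)O[Si](CC)(CC)CC
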